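## The problem

Compound 24 is a spiro[5.5]undecane: ring A (C2–C7; C1 is the methyl on C2, C6 carries two methyls) and ring B (C7–C12) share the quaternary carbon C7. C7 lies between the fully substituted C6 and the branched C2, so every bond to it forms under heavy steric pressure. It is a stereocentre only because the two arms of ring B differ (C8–C9 against C12–C11), so the arms must be told apart from the moment ring B closes. Of the six stereocentres, C2 can be set early and carried, and C7 must be set from C2 (C12 cis to the C2 methyl). C4 and C5 (OH and Br, both on the face of ring A that holds the C2 methyl and C12) can take their cue from C2 and C7. C10 and C11 can be reached only through C7: Br on C11 stands on the face of ring B that carries C6, and Cl on C10 is trans to it, on the face that carries C2. The tertiary chloride next to a secondary bromide will not survive base, reducing metals or warm ionising media, and the bromohydrin is base-sensitive, so the halogens come last. Two features allow a short plan. In ring B, C10 is 1,4 to C7, the pattern of a 4,4-disubstituted cyclohex-2-enone whose C12 was an aldehyde carbon on C7 and whose C8–C11 came from methyl vinyl ketone. In ring A, C6 has no hydrogen, so a C4–C5 double bond cannot migrate, is opened by nucleophiles only at C4, and can stand in for the bromohydrin through the whole route.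

## Retrosynthesis

**Ring A halohydrin (C4–O, C5–Br).** The last centre to be set is C4: 24 comes from bromo ketone 23 by hydride reduction. Bromide as a nucleophile (epoxide or cyclic sulfate opening) would attack the less hindered C4, so bromine must arrive as an electrophile. 23 is therefore the oxidised form of the trans-bromohydrin 22, made from alkene 21 with NBS and water. Alkene 21 has two stereocentres fewer. The forward steps ask that water open the bromonium ion at C4 on the face away from the C2 methyl, and that hydride later attack C4 from that same face.

**Ring B halides (C10–Cl, C10–CH3, C11–Br).** 21 is cut at C10–Cl to tertiary alcohol 20, at C10–CH3 to bromo ketone 19, and at C11–Br to enone 17. Adding BrCl across a C10–C11 double bond was weighed. Its face is decided when chloride opens the bromonium ion, and the chair-like trans-diaxial opening would put bromine on the C2 face, the wrong one. The chosen order sets C11 first, where steric approach and stability agree. On ring B, C2 rather than C6 should lie axial at C7: an axial C6 would push a methyl into ring B, whereas an axial C2 turns only its hydrogen inward. A C10–C11 enolate is then brominated from the C6 face, and the equatorial bromide formed is also the stable epimer. C10 follows stereospecifically, because a cation at C10 is bridged by the C11 bromine and opened by chloride trans to it. This needs a regiodefined C10–C11 enolate, which only enone 17 with its two different arms can give.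

**Ring B and the spiro centre (C7–C8, C11–C12).** Enone 17 is cut to aldehyde 13 and methyl vinyl ketone 14: enamine 15 adds through C7 to 14, and keto aldehyde 16 condenses. Compared with alkylating a ring A ketone at C7, the aldehyde has a single α-hydrogen, which removes every regiochemical question. It also delivers ring B with one carbonyl at C10 and the arms differentiated. 13 is a monocyclic C10 aldehyde with one fixed stereocentre. The forward step must build a quaternary centre between two branched carbons, anti to the C2 methyl.

**The aldehyde carbon (C7–C12).** 13 is cut at the formyl carbon to ketone 9, through alcohol 12 and diene 10 (methylenation, anti-Markovnikov hydration, oxidation). Two shorter homologations were set aside. Alkoxymethylene phosphorus ylides are strong bases and slow with so hindered a ketone, which endangers the centre α to the carbonyl. A sulfur-ylide epoxide would have to rearrange through a cation at C7, where a methyl shift from C6 would give an allylic cation. The chosen sequence is one step longer but has no strong base and no cation, and 9-BBN supplies the selectivity for the terminal over the ring alkene.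

**The C2 methyl (C1–C2).** Ketone 9 is cut at the methyl group to hydrazone 8 and, through azaenolate 7, to hydrazone 6 of achiral ketone 4 with RAMP 5. An oxygen at C5, from enantioselective monoreduction of dione 1, was weighed as both the source of chirality and the latent alkene. It was not adopted, for three reasons:
- Next to the gem-dimethyl carbon such a group has almost no equatorial preference, so a C2 methyl cannot be set relative to it by equilibration.
- In the enamine of the key step it would sit axial on the face that 14 must use.
- Its late dehydration at a neopentyl carbon invites methyl migration.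

Reagent control by the auxiliary makes C2 independent of every other centre, at the price of three steps.

**The ring A alkene.** Ketone 4 is cut back to dione 1 through enol triflate 3 (monoenolate 2). One of the two equivalent carbonyls becomes the C4–C5 double bond by triflation and hydrogenolysis, without a carbocation. Dione 1 is commercial.

## Roads not taken

**Alternative 1:** photocycloaddition, then reductive cyclobutane cleavage.
- **Cut:** C7–C2, with a temporary C12–C1 bond.
- **Forward step:** irradiation (about 350 nm) of enone A1 gives cyclobutane A2. Li/NH3 or SmI2 then breaks the C12–C1 bond α to the ketone, leaving spiro ketone A3 with C1 as the C2 methyl.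
- **Merits:** C7 is formed intramolecularly, so nothing has to attack a carbon between two branched centres from outside. The cis-fused cyclobutane forces C1 and C12 onto the same face of ring A, exactly as in 24. On both counts this road is safer than the chosen one.
- **Weak points:** the ring B carbonyl ends at C11, not C10. The C10 methyl must then be introduced by enolate alkylation in competition with C12. The halides can only be added to a C10–C11 alkene made from that ketone, with no element to choose the face. A1 needs a tertiary carbon on the enone, a C5 stereocentre as the sole source of absolute configuration, and a four-atom tether for which straight and crossed addition compete. The C5 oxygen must later be eliminated at a neopentyl carbon.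
- **Comparison:** the chosen plan joins two small pieces in one step and places the ring B carbonyl where the halogens need it; it pays with a harder bond formation at C7.

**Alternative 2:** double Michael spiroannulation.
- **Cut:** C6–C7 and C2–C7.
- **Forward step:** 5-methylcyclohexane-1,3-dione A4 adds through its central carbon to both unsaturated termini of (E)-hept-2-en-5-yn-4-one A5, giving spiro enone-dione A6 in one step.
- **Merits:** it is the shortest entry to the skeleton (one step against nine). The nucleophile is a stabilised dicarbonyl carbanion, and C6 is still trigonal, so congestion is avoided. Ring A would be well served: the C4 ketone is present, and adding the second methyl to C6 by cuprate addition would leave a regiodefined C5 enolate for bromination. In these respects it is better than the chosen plan.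
- **Weak points:** ring B is oxidised in the wrong places. The C8 and C12 ketones must both be removed, and nothing marks C10 or C11 for chlorine and bromine. C7 is not a stereocentre in A6, so the arms of ring B would have to be differentiated afterwards. C10 is formed as a mixture and C2 without absolute control.
- **Comparison:** the chosen plan offers a single ring B carbonyl at C10, arms that are different from the start, and C2 fixed in absolute terms.

**Alternative 3:** double alkylation of a chiral-pool enone.
- **Cut:** C7–C12 and C7–C8.
- **Forward step:** the α'-enolate of (S)-5-methylcyclohex-2-en-1-one A7 is alkylated by the allylic bromide end of (Z)-1-bromo-5-iodo-3-methylpent-2-ene A8, re-enolised and closed on the iodide end to give spiro dienone A9.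
- **Merits:** C2 comes from the chiral pool with no auxiliary, a clear advantage over the three steps spent here. The ring closure anti to the C2 methyl sets C7 correctly. Ring B arrives with its methyl and the C10–C11 alkene, and ring A with the C4–C5 alkene.
- **Weak points:** C6 is a ketone, and turning a carbonyl next to the spiro centre into a gem-dimethyl group takes several steps and must be done in the presence of two other alkenes. Without a C10 carbonyl the ring B halides can only come from direct bromochlorination, whose face is uncontrolled. A7 belongs to the rarer enantiomeric series of pulegone.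
- **Comparison:** the chosen plan has the gem-dimethyl group in place before C7 is made, and the C10 ketone as the handle for stereocontrolled halogenation.

Key step: step 9

Remarks on the chemistry:
- Locants C1–C12 in the names of the spiro compounds are those of the skeleton defined under "The problem", and the CIP descriptors refer to these locants.
- The sense of induction in step 4 follows the standard model of the hydrazone method, in which the SAMP hydrazone of cyclohexanone gives (R)-2-methylcyclohexanone. RAMP is therefore expected to give the (6S) ketone 9; SAMP would replace it if the sense proved opposite.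
- Ion pairs and metal-bound transients named in the Why lines are not counted as compounds.

## Route

Step 1
Reactants: 1 2,2-dimethylcyclohexane-1,3-dione
Product: 3 6,6-dimethyl-5-oxocyclohex-1-en-1-yl trifluoromethanesulfonate, via potassium enolate 2 (not isolated)
Conditions: KN(SiMe3)2 (1.05 equiv), THF, −78 °C; then PhNTf2, −78 → 0 °C
Reagents that add atoms: N-phenylbis(trifluoromethanesulfonimide), O=S(=O)(N(c1ccccc1)S(=O)(=O)C(F)(F)F)C(F)(F)F
Why: Kinetic enolate O-triflation; the dione can enolise only away from the quaternary carbon, one equivalent of base gives monoenolate 2, and one carbonyl becomes the handle for the C4–C5 alkene.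

Step 2
Reactants: 3 6,6-dimethyl-5-oxocyclohex-1-en-1-yl trifluoromethanesulfonate
Product: 4 2,2-dimethylcyclohex-3-en-1-one
Conditions: Pd(OAc)2 (5 mol %), PPh3, HCO2H, Bu3N, DMF, 60 °C
Reagents that add atoms: none
Why: Palladium-catalysed formate hydrogenolysis of an enol triflate; the alkene is placed without a cation next to the quaternary carbon and cannot move into conjugation because that carbon bears no hydrogen.

Step 3
Reactants: 4 2,2-dimethylcyclohex-3-en-1-one; 5 (R)-1-amino-2-(methoxymethyl)pyrrolidine (RAMP)
Product: 6 (2R)-N-[(1E)-2,2-dimethylcyclohex-3-en-1-ylidene]-2-(methoxymethyl)pyrrolidin-1-amine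
Conditions: TsOH (cat.), cyclohexane, reflux, Dean–Stark
Reagents that add atoms: none
Why: Hydrazone condensation; the amino nitrogen settles anti to the quaternary carbon, the geometry the Enders alkylation needs.

Step 4
Reactants: 6 (2R)-N-[(1E)-2,2-dimethylcyclohex-3-en-1-ylidene]-2-(methoxymethyl)pyrrolidin-1-amine
Product: 8 (2R)-2-(methoxymethyl)-N-[(1E,6S)-2,2,6-trimethylcyclohex-3-en-1-ylidene]pyrrolidin-1-amine, via lithium azaenolate 7 (not isolated)
Conditions: LiN(i-Pr)2, THF, 0 °C; then MeI, −100 °C → rt
Reagents that add atoms: iodomethane, CI
Why: Enders RAMP-hydrazone alkylation; the only α-hydrogens are at C6, and the chelated azaenolate 7 is methylated on the face left open by the methoxymethyl arm, which with RAMP should give the (6S) centre, the later C2.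

Step 5
Reactants: 8 (2R)-2-(methoxymethyl)-N-[(1E,6S)-2,2,6-trimethylcyclohex-3-en-1-ylidene]pyrrolidin-1-amine
Product: 9 (6S)-2,2,6-trimethylcyclohex-3-en-1-one
Conditions: sat. aq. oxalic acid, Et2O, rt
Reagents that add atoms: water, O
Why: Two-phase oxalic acid hydrolysis of the hydrazone, a cleavage known to leave α-stereocentres untouched and to return the auxiliary; 9 is volatile and configurationally labile and is used at once.

Step 6
Reactants: 9 (6S)-2,2,6-trimethylcyclohex-3-en-1-one
Product: 10 (5S)-3,3,5-trimethyl-4-methylidenecyclohex-1-ene
Conditions: Cp2TiMe2, toluene, 70 °C, dark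
Reagents that add atoms: dimethyltitanocene Cp2TiMe2, C[Ti](C)(C1C=CC=C1)C1C=CC=C1
Why: Petasis methylenation; the titanium methylidene is not basic, so the hindered, enolisable ketone should be olefinated without epimerising the adjacent methyl-bearing centre.

Step 7
Reactants: 10 (5S)-3,3,5-trimethyl-4-methylidenecyclohex-1-ene
Product: 12 [(6S)-2,2,6-trimethylcyclohex-3-en-1-yl]methanol (C1 epimers), via alkylborane 11 (not isolated)
Conditions: 9-BBN, THF, 0 → 50 °C; then NaOH, H2O2, 0 °C → rt
Reagents that add atoms: hydrogen peroxide, OO
Why: Hydroboration–oxidation; 9-BBN puts boron on the terminal carbon of the 1,1-disubstituted alkene far faster than on the cis-disubstituted ring alkene beside the quaternary carbon, and the new centre at C1 is irrelevant because it becomes trigonal in step 9.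

Step 8
Reactants: 12 [(6S)-2,2,6-trimethylcyclohex-3-en-1-yl]methanol (C1 epimers)
Product: 13 (6S)-2,2,6-trimethylcyclohex-3-ene-1-carbaldehyde (C1 epimers)
Conditions: Dess–Martin periodinane, CH2Cl2, 0 °C → rt
Reagents that add atoms: none
Why: Dess–Martin oxidation of a primary alcohol under neutral conditions; the methyl-bearing centre is β to the carbonyl group and cannot epimerise.

Step 9
Reactants: 13 (6S)-2,2,6-trimethylcyclohex-3-ene-1-carbaldehyde (C1 epimers); 14 methyl vinyl ketone (but-3-en-2-one)
Product: 17 (2S,7R)-2,6,6-trimethylspiro[5.5]undeca-4,11-dien-10-one, via pyrrolidine enamine 15 (not isolated), via keto aldehyde 16 (not isolated)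
Conditions: pyrrolidine, TsOH (cat.), toluene, reflux (−H2O); then slow addition of 14, rt → 45 °C; then AcOH, NaOAc, H2O, reflux
Reagents that add atoms: none
Why: Stork enamine Michael addition followed by intramolecular aldol condensation, that is, the Robinson annulation of an α,α-disubstituted aldehyde with methyl vinyl ketone to a 4,4-disubstituted cyclohex-2-enone, which is the closest known reaction type. Pyrrolidine converts 13 into the exocyclic enamine 15, whose nucleophilic carbon C7 adds to the terminus of 14 and forms C7–C8 and the quaternary centre; buffered hydrolysis releases keto aldehyde 16. In 16 the aldehyde has no α-hydrogen, so only the ketone enolises; the enolate toward the methyl group (C11) attacks the aldehyde carbon C12 in a 6-(enolendo)-exo-trig aldol and loss of water gives ring B as the enone, whereas the enolate toward C9 could only close a four-membered ring. The one new stereocentre, C7, is controlled by C2: in 15 the nitrogen lies syn to C2 (C6 has no hydrogen to put in the plane), 1,3-allylic strain turns the C2 methyl axial, and this methyl together with the axial methyl of C6 covers one face of the enamine, so 14 should bond on the other face, which puts C8 trans and the former aldehyde carbon C12 cis to the C2 methyl as in 24. The step thus needs facial selectivity at C7, secured by the C2 methyl, and C-alkylation at a very hindered carbon in competition with polymerisation of 14, which is met by adding 14 slowly to the preformed enamine. The two arms of ring B emerge different (saturated C8–C9, unsaturated C11–C12), which is what lets step 10 address C11 alone.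

Step 10
Reactants: 17 (2S,7R)-2,6,6-trimethylspiro[5.5]undeca-4,11-dien-10-one
Product: 19 (2S,7S,11S)-11-bromo-2,6,6-trimethylspiro[5.5]undec-4-en-10-one, via lithium enolate 18 (not isolated)
Conditions: LiBH(s-Bu)3, THF, −78 °C; then NBS, THF, −78 °C
Reagents that add atoms: N-bromosuccinimide, O=C1CCC(=O)N1Br
Why: Conjugate reduction of a β-unsubstituted cyclohexenone by the trialkylborohydride gives only the C10–C11 enolate 18, which is brominated at C11; C2 of ring A lies axial over one face of ring B, so bromine should enter from the C6 face, and the equatorial bromide formed is also the more stable epimer.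

Step 11
Reactants: 19 (2S,7S,11S)-11-bromo-2,6,6-trimethylspiro[5.5]undec-4-en-10-one
Product: 20 (2S,7S,11S)-11-bromo-2,6,6,10-tetramethylspiro[5.5]undec-4-en-10-ol (C10 epimers)
Conditions: MeLi, CeCl3, THF, −78 °C; AcOH quench at −78 °C
Reagents that add atoms: methyllithium, [Li]C
Why: Organocerium 1,2-addition to an α-bromo ketone, which avoids enolisation and bromide displacement; the C10 configuration is of no consequence because both epimers pass through the same bromonium ion in step 12, and the cold quench prevents epoxide closure.

Step 12
Reactants: 20 (2S,7S,11S)-11-bromo-2,6,6,10-tetramethylspiro[5.5]undec-4-en-10-ol (C10 epimers)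
Product: 21 (2S,7S,10S,11S)-11-bromo-10-chloro-2,6,6,10-tetramethylspiro[5.5]undec-4-ene
Conditions: HCl (g), CH2Cl2, −40 → 0 °C
Reagents that add atoms: hydrogen chloride, Cl
Why: Unimolecular substitution of a tertiary alcohol with neighbouring-bromine participation; ionisation at C10 gives the bromonium ion bridged on the face the C11 bromine already occupies, and chloride opens it at the tertiary carbon from the other face, so Cl should end trans to Br on the C2 face whatever the carbinol configuration. Ionisation at C10 is reversible under these conditions, which favours the diequatorial tertiary chloride.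

Step 13
Reactants: 21 (2S,7S,10S,11S)-11-bromo-10-chloro-2,6,6,10-tetramethylspiro[5.5]undec-4-ene
Product: 23 (2S,5S,7S,10S,11S)-5,11-dibromo-10-chloro-2,6,6,10-tetramethylspiro[5.5]undecan-4-one, via trans-bromohydrin 22 (not isolated)
Conditions: NBS, THF–H2O (4:1), 0 °C; then IBX, DMSO, rt
Reagents that add atoms: N-bromosuccinimide, O=C1CCC(=O)N1Br; water, O
Why: Bromohydrin formation then alcohol oxidation, a known one-flask route from alkenes to α-bromo ketones; water can open the reversibly formed bromonium ion only at C4 (C5 is neopentyl) and only from the face opposite the axial C2 methyl, so the ion that goes on should be the one with bromine on the methyl face, the C5 configuration of 24. IBX then erases the C4 carbinol centre, which has the wrong configuration.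

Step 14
Reactants: 23 (2S,5S,7S,10S,11S)-5,11-dibromo-10-chloro-2,6,6,10-tetramethylspiro[5.5]undecan-4-one
Product: 24 (2S,4R,5S,7S,10S,11S)-5,11-dibromo-10-chloro-2,6,6,10-tetramethylspiro[5.5]undecan-4-ol
Conditions: NaBH4, CeCl3·7H2O, MeOH–CH2Cl2, −78 °C
Reagents that add atoms: none
Why: Luche-type hydride reduction of an α-bromo ketone; hydride should attack C4 from the face opposite the C5 bromine and the C2 and C6 methyl groups that flank the other face, giving the C4 alcohol cis to bromine (4R). Low temperature and the cerium salt keep C5 from epimerising, and a cis-bromohydrin cannot close to an epoxide.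

## Compound list

1 | 2,2-dimethylcyclohexane-1,3-dione | CC1(C)C(=O)CCCC1=O | starting material
2 | potassium 6,6-dimethyl-5-oxocyclohex-1-en-1-olate | CC1(C)C(=O)CCC=C1[O-].[K+] | intermediate (not isolated)
3 | 6,6-dimethyl-5-oxocyclohex-1-en-1-yl trifluoromethanesulfonate | CC1(C)C(=O)CCC=C1OS(=O)(=O)C(F)(F)F | intermediate
4 | 2,2-dimethylcyclohex-3-en-1-one | CC1(C)C=CCCC1=O | intermediate
5 | (R)-1-amino-2-(methoxymethyl)pyrrolidine (RAMP) | COC[C@H]1CCCN1N | starting material
6 | (2R)-N-[(1E)-2,2-dimethylcyclohex-3-en-1-ylidene]-2-(methoxymethyl)pyrrolidin-1-amine | COC[C@H]1CCCN1/N=C1/C(C)(C)C=CCC1 | intermediate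
7 | lithium (6,6-dimethylcyclohexa-1,4-dien-1-yl)[(2R)-2-(methoxymethyl)pyrrolidin-1-yl]azanide (azaenolate of 6) | COC[C@H]1CCCN1[N-]C1=CCC=CC1(C)C.[Li+] | intermediate (not isolated)
8 | (2R)-2-(methoxymethyl)-N-[(1E,6S)-2,2,6-trimethylcyclohex-3-en-1-ylidene]pyrrolidin-1-amine | C[C@H]1CC=CC(C)(C)/C1=N/N1CCC[C@@H]1COC | intermediate
9 | (6S)-2,2,6-trimethylcyclohex-3-en-1-one | C[C@H]1CC=CC(C)(C)C1=O | intermediate
10 | (5S)-3,3,5-trimethyl-4-methylidenecyclohex-1-ene | C[C@H]1CC=CC(C)(C)C1=C | intermediate
11 | 9-{[(6S)-2,2,6-trimethylcyclohex-3-en-1-yl]methyl}-9-borabicyclo[3.3.1]nonane (C1 epimers) | C[C@H]1CC=CC(C)(C)C1CB1C2CCCC1CCC2 | intermediate (not isolated)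
12 | [(6S)-2,2,6-trimethylcyclohex-3-en-1-yl]methanol (C1 epimers) | C[C@H]1CC=CC(C)(C)C1CO | intermediate
13 | (6S)-2,2,6-trimethylcyclohex-3-ene-1-carbaldehyde (C1 epimers) | C[C@H]1CC=CC(C)(C)C1C=O | intermediate
14 | methyl vinyl ketone (but-3-en-2-one) | CC(=O)C=C | starting material
15 | 1-{(E)-[(6S)-2,2,6-trimethylcyclohex-3-en-1-ylidene]methyl}pyrrolidine | C[C@H]1CC=CC(C)(C)/C1=C/N1CCCC1 | intermediate (not isolated)
16 | (1S,6S)-2,2,6-trimethyl-1-(3-oxobutyl)cyclohex-3-ene-1-carbaldehyde | C[C@H]1CC=CC(C)(C)[C@]1(C=O)CCC(C)=O | intermediate (not isolated)
17 | (2S,7R)-2,6,6-trimethylspiro[5.5]undeca-4,11-dien-10-one | C[C@H]1CC=CC(C)(C)[C@]12CCC(=O)C=C2 | intermediate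
18 | lithium (2S,7S)-2,6,6-trimethylspiro[5.5]undeca-4,10-dien-10-olate | C[C@H]1CC=CC(C)(C)[C@]12CCC([O-])=CC2.[Li+] | intermediate (not isolated)
19 | (2S,7S,11S)-11-bromo-2,6,6-trimethylspiro[5.5]undec-4-en-10-one | C[C@H]1CC=CC(C)(C)[C@]12CCC(=O)[C@@H](Br)C2 | intermediate
20 | (2S,7S,11S)-11-bromo-2,6,6,10-tetramethylspiro[5.5]undec-4-en-10-ol (C10 epimers) | C[C@H]1CC=CC(C)(C)[C@]12CCC(C)(O)[C@@H](Br)C2 | intermediate
21 | (2S,7S,10S,11S)-11-bromo-10-chloro-2,6,6,10-tetramethylspiro[5.5]undec-4-ene | C[C@H]1CC=CC(C)(C)[C@]12CC[C@](C)(Cl)[C@@H](Br)C2 | intermediate
22 | (2S,4S,5S,7S,10S,11S)-5,11-dibromo-10-chloro-2,6,6,10-tetramethylspiro[5.5]undecan-4-ol | C[C@H]1C[C@H](O)[C@@H](Br)C(C)(C)[C@]12CC[C@](C)(Cl)[C@@H](Br)C2 | intermediate (not isolated)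
23 | (2S,5S,7S,10S,11S)-5,11-dibromo-10-chloro-2,6,6,10-tetramethylspiro[5.5]undecan-4-one | C[C@H]1CC(=O)[C@@H](Br)C(C)(C)[C@]12CC[C@](C)(Cl)[C@@H](Br)C2 | intermediate
24 | (2S,4R,5S,7S,10S,11S)-5,11-dibromo-10-chloro-2,6,6,10-tetramethylspiro[5.5]undecan-4-ol | C[C@H]1C[C@@H](O)[C@@H](Br)C(C)(C)[C@]12CC[C@](C)(Cl)[C@@H](Br)C2 | target

## Step count and least certain steps

Total: 14 steps. Longest linear sequence: 14 steps (1 to 24); 5 and 14 are purchased and enter directly.

**Step 9 (key step).** The most likely failure is that the bond to C7 forms too slowly. Both enamine formation and C-alkylation occur at a carbon held between a quaternary and a tertiary centre, and 14 may polymerise or N-alkylate meanwhile. A second risk is erosion of facial selectivity if the C2 methyl is not held axial. The fallback sets out from 13 and comes back at 17. 13 is silylated (TMSCl, Et3N, NaI, MeCN) to the trimethylsilyl enol ether of the aldehyde F1. Lewis-acid-promoted Mukaiyama–Michael addition of F1 to 14 (TiCl4 or BF3·OEt2, CH2Cl2, −78 °C), in which an activated, small acceptor meets a neutral nucleophile, gives keto aldehyde 16, now isolated. KOH in MeOH then effects the aldol condensation to 17.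

**Step 10.** The borohydride may reduce the C10 carbonyl directly instead of adding to C12, because C12 sits next to the crowded spiro centre. Bromination may also take place in part on the C2 face. The fallback sets out from 17 and comes back at 19. RhCl(PPh3)3-catalysed 1,4-hydrosilylation with Et3SiH (toluene, 60 °C), a hydrometalation that is less sensitive to the bulk at C12, gives the triethylsilyl enol ether F2, which is isolated. NBS in THF at −78 °C then brominates it at C11; an axial C11 epimer can be equilibrated through the enol before step 11.

**Step 12.** The tertiary cation may lose a proton to give allylic bromides, chloride may open the bromonium ion at C11 (exchange of the halogen positions), or HCl may add to the C4–C5 alkene. The fallback sets out from 17 and comes back at 21 without passing through 19 and 20. LiBH(s-Bu)3 then PhNTf2 gives the C10 enol triflate F3. Fe(acac)3-catalysed coupling with MeMgBr gives the 10-methyl diene F4. Bu4NBrCl2 in CH2Cl2 at −78 °C adds BrCl across the more electron-rich C10–C11 alkene with Cl at the tertiary carbon. 21 is then separated from the isomer carrying bromine on the C2 face, which this sequence cannot exclude.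

**Step 13.** The hindered C4–C5 alkene may react slowly, so that allylic bromination at C3 or loss of HCl from ring B in the wet polar medium competes. The fallback sets out from 20 and comes back at 23; it changes the order so that ring A is oxidised before the labile tertiary chloride exists. 20 is treated with NBS in THF–H2O and then IBX in DMSO to give the ring A bromo ketone with the C10 alcohol intact, F5. HCl in CH2Cl2 (as in step 12) then installs the chloride and gives 23.

**Step 14.** Hydride delivery may occur in part on the methyl face, returning the trans-bromohydrin 22, or C5 may epimerise under the basic borohydride before reduction. The fallback sets out from 23 and comes back at 24 with no new compound; it hands facial control from the substrate to a chiral reagent. Reduction uses (S)-2-methyl-CBS-oxazaborolidine and catecholborane (toluene, −78 °C). By the usual model this catalyst treats the brominated C5 as the large substituent and delivers hydride to the face that gives the (4R) alcohol, under non-basic conditions.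

## Further compounds

F1 | step 9 | trimethyl({(E)-[(6S)-2,2,6-trimethylcyclohex-3-en-1-ylidene]methyl}oxy)silane | C[C@H]1CC=CC(C)(C)/C1=C/O[Si](C)(C)C
F2 | step 10 | triethyl{[(2S,7S)-2,6,6-trimethylspiro[5.5]undeca-4,10-dien-10-yl]oxy}silane | C[C@H]1CC=CC(C)(C)[C@]12CCC(O[Si](CC)(CC)CC)=CC2
F3 | step 12 | (2S,7S)-2,6,6-trimethylspiro[5.5]undeca-4,10-dien-10-yl trifluoromethanesulfonate | C[C@H]1CC=CC(C)(C)[C@]12CCC(OS(=O)(=O)C(F)(F)F)=CC2
F4 | step 12 | (2S,7S)-2,6,6,10-tetramethylspiro[5.5]undeca-4,10-diene | C[C@H]1CC=CC(C)(C)[C@]12CCC(C)=CC2
F5 | step 13 | (2S,5S,7S,11S)-5,11-dibromo-10-hydroxy-2,6,6,10-tetramethylspiro[5.5]undecan-4-one (C10 epimers) | C[C@H]1CC(=O)[C@@H](Br)C(C)(C)[C@]12CCC(C)(O)[C@@H](Br)C2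
F0 | step 14 | none | none
A1 | alternative 1 | 3-[(3S)-3-{[tert-butyl(dimethyl)silyl]oxy}-2-methylhept-6-en-2-yl]cyclohex-2-en-1-one | C=CCC[C@H](O[Si](C)(C)C(C)(C)C)C(C)(C)C1=CC(=O)CCC1
A2 | alternative 1 | tricyclic photoadduct (cyclobutane C7–C2–C1–C12, ring B ketone at C11, C5 silyl ether) | C4[C@H]1CC[C@H](O[Si](C)(C)C(C)(C)C)C(C)(C)[C@]12CCCC(=O)[C@@H]24
A3 | alternative 1 | spiro ketone after cyclobutane cleavage (ring B ketone at C11, C2 methyl cis to C12, C5 silyl ether) | C[C@H]1CC[C@H](O[Si](C)(C)C(C)(C)C)C(C)(C)[C@]12CCCC(=O)C2
A4 | alternative 2 | 5-methylcyclohexane-1,3-dione | CC1CC(=O)CC(=O)C1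
A5 | alternative 2 | (E)-hept-2-en-5-yn-4-one | C/C=C/C(=O)C#CC
A6 | alternative 2 | spiro enone-dione (ring A: C2 methyl, C4 ketone, C5–C6 alkene with C6 methyl; ring B: C8 and C12 ketones; one C10 epimer drawn) | C[C@H]1CC(=O)C=C(C)[C@]12C(=O)C[C@H](C)CC2=O
A7 | alternative 3 | (S)-5-methylcyclohex-2-en-1-one | C[C@H]1CC=CC(=O)C1
A8 | alternative 3 | (Z)-1-bromo-5-iodo-3-methylpent-2-ene | BrC/C=C(\CCI)C
A9 | alternative 3 | spiro dienone (ring A: C6 ketone, C4–C5 alkene, C2 methyl; ring B: C10–C11 alkene with C10 methyl) | C[C@H]1CC=CC(=O)[C@]12CCC(C)=CC2
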